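**Retrosynthetic overview**

1. Target 27 ← desilylation and graded acylation (C6 acetate; C7 and C11 isobutyrates) of triol 22. C4=C18 comes from the C4 ketone (Lombardo), the butenolide C13–C16 from an acrylate ring-closing metathesis, and C11–C12 from a chelation-controlled Barbier allylation of the C11 aldehyde 16.
2. Key disconnection: both rings of the trans-decalin are cut at once, at C5–C10 (ring A) and C8–C9 (ring B). Decalin 15 carries the quaternary carbons C5 and C9 (the 1,3-diaxial C19/C20 methyl pair), C10–H and the C8 tertiary carbinol. It comes from the acyclic alkene–enal–ketone 12 in one HAT-initiated Giese/aldol bicyclization; ring A closes first, ring B second, in the same flask.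
3. 12 ← Ni/Cr union at C4–C5 of vinyl triflate 4 (C5–C8, C17, C19; from D-tartrate; carries C6 and C7) with aldehyde 10 (C1–C4, C9–C11, C20; from the (R)-hydroxymethyl-butyrolactone; carries C1).

Key step: step 8

Remark: atoms carry clerodane numbers (decalin C1–C10; C18 = exocyclic methylene carbon on C4; C19 = methyl on C5; C17 = methyl on C8; C20 = methyl on C9; side chain C11–C16); α/β refer to the usual drawing with C19 α.
Assumption: the two chiral-pool compounds 1 and 5 and all reagents named are taken as commercial; C4 of 11–15 is a temporary stereocentre that becomes the ketone in step 9.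

**Step 1**
Reactants: 1 dimethyl (4S,5S)-2,2-dimethyl-1,3-dioxolane-4,5-dicarboxylate
Product: 3 (4S,5S)-4,5-diacetyl-2,2-dimethyl-1,3-dioxolane, via bis-Weinreb amide 2 (not isolated)
Conditions: MeNHOMe·HCl (3 equiv), i-PrMgCl (6 equiv), THF, −20 °C; then MeMgBr (3 equiv), −20 → 0 °C
Reagents that add atoms: methylmagnesium bromide (C[Mg]Br); N,O-dimethylhydroxylamine hydrochloride (CNOC.Cl)
Why: Ester-to-Weinreb-amide exchange with the magnesium amide made in situ, then Grignard addition to the chelated Weinreb amides, which stops at the ketone; the N-methoxy-N-methylamino groups are carried only by 2 and leave again in the Grignard stage, while the trans-dioxolane centres (C6, C7) come from the chiral pool and should not be enolised at low temperature.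

**Step 2**
Reactants: 3 (4S,5S)-4,5-diacetyl-2,2-dimethyl-1,3-dioxolane
Product: 4 1-[(4S,5S)-5-acetyl-2,2-dimethyl-1,3-dioxolan-4-yl]ethenyl trifluoromethanesulfonate
Conditions: KHMDS (0.95 equiv), THF, −78 °C; then PhNTf2, −78 → −20 °C; recovered 3 is recycled
Reagents that add atoms: N-phenylbis(trifluoromethanesulfonimide) (O=S(=O)(N(c1ccccc1)S(=O)(=O)C(F)(F)F)C(F)(F)F)
Why: Kinetic enolisation at a methyl group and O-triflation (enol triflate formation); the two acetyl groups are homotopic, so mono-triflation with a deficit of base desymmetrises 3, and the trans-fused dioxolane blocks an intramolecular aldol.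

**Step 3**
Reactants: 5 (5R)-5-(hydroxymethyl)oxolan-2-one
Product: 7 ethyl (2E)-2-methyl-3-[(2R)-5-oxooxolan-2-yl]prop-2-enoate, via lactone aldehyde 6 (not isolated)
Conditions: Dess–Martin periodinane, CH2Cl2, 0 °C → rt; then Ph3P=C(CH3)CO2Et, rt
Reagents that add atoms: ethyl 2-(triphenylphosphoranylidene)propanoate (CCOC(=O)C(C)=P(c1ccccc1)(c1ccccc1)c1ccccc1)
Why: Dess–Martin oxidation and Wittig olefination with a stabilised α-branched ylide, which should give the E-trisubstituted enoate (C10=C9 with C20 and C11); C1 comes from the chiral pool.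

**Step 4**
Reactants: 7 ethyl (2E)-2-methyl-3-[(2R)-5-oxooxolan-2-yl]prop-2-enoate
Product: 9 ethyl (2E,4R)-4-(tert-butyldimethylsilyloxy)-7-[methoxy(methyl)amino]-2-methyl-7-oxohept-2-enoate, via hydroxy Weinreb amide 8 (not isolated)
Conditions: MeNHOMe·HCl, i-PrMgCl, THF, −20 °C; aqueous work-up; then TBSCl, imidazole, DMF, rt
Reagents that add atoms: N,O-dimethylhydroxylamine hydrochloride (CNOC.Cl); tert-butyldimethylsilyl chloride (CC(C)(C)[Si](C)(C)Cl)
Why: Weinreb aminolysis of the γ-lactone, which is more electrophilic than the hindered conjugated ester, and silylation of the freed C1 hydroxyl before it can relactonise.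

**Step 5**
Reactants: 9 ethyl (2E,4R)-4-(tert-butyldimethylsilyloxy)-7-[methoxy(methyl)amino]-2-methyl-7-oxohept-2-enoate
Product: 10 (4R,5E)-4-(tert-butyldimethylsilyloxy)-7-hydroxy-6-methylhept-5-enal
Conditions: DIBAL-H (4 equiv), CH2Cl2, −78 °C; Rochelle salt work-up
Reagents that add atoms: none
Why: DIBAL-H reduction takes the Weinreb amide only to the aldehyde (chelated hemiaminal until work-up) and the enoate by 1,2-reduction to the allylic alcohol.

**Step 6**
Reactants: 4 1-[(4S,5S)-5-acetyl-2,2-dimethyl-1,3-dioxolan-4-yl]ethenyl trifluoromethanesulfonate; 10 (4R,5E)-4-(tert-butyldimethylsilyloxy)-7-hydroxy-6-methylhept-5-enal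
Product: 11 1-[(4S,5R)-5-[(3R,6R,7E)-6-(tert-butyldimethylsilyloxy)-3,9-dihydroxy-8-methylnona-1,7-dien-2-yl]-2,2-dimethyl-1,3-dioxolan-4-yl]ethanone
Conditions: CrCl2 (4 equiv), NiCl2 (2 mol %), chiral sulfonamide–oxazoline ligand for asymmetric Ni/Cr coupling (enantiomer that favours 4R), Et3N, THF, rt
Reagents that add atoms: none
Why: Nozaki–Hiyama–Kishi coupling forms C4–C5 by adding the alkenyl chromium species to the aldehyde in the presence of the methyl ketone and the free hydroxyl; the ligand sets the temporary C4 carbinol (4R, α), and its C4 epimer would converge in step 9.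

**Step 7**
Reactants: 11 seco-diol
Product: 12 (2E,4R,7R)-8-[(4R,5S)-5-acetyl-2,2-dimethyl-1,3-dioxolan-4-yl]-4-(tert-butyldimethylsilyloxy)-7-hydroxy-2-methylnona-2,8-dienal
Conditions: TEMPO (10 mol %), PhI(OAc)2 (1.1 equiv), CH2Cl2, rt
Reagents that add atoms: none
Why: Oxoammonium (TEMPO) oxidation is selective for the primary allylic alcohol over the hindered secondary C4 carbinol and should give the E-enal without touching the alkenes.

**Step 8**
Reactants: 12 acyclic alkene–enal–ketone
Product: 15 trans-decalin hydroxy aldehyde (1β-OTBS; 4α-OH; 5α-CH3; 6α,7β-O-isopropylidene; 8β-OH; 8α-CH3; 9α-CH3; 9β-CHO; 10β-H), via C5 radical 13 (not isolated), via monocyclic C9 radical 14 (not isolated)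
Conditions: Fe(acac)3 (0.5 equiv), Ph(i-PrO)SiH2 (2.5 equiv), i-PrOH/1,2-dichloroethane (1:9), 0.005 M, 0 °C → rt
Reagents that add atoms: none
Why: Iron-hydride hydrogen-atom transfer to the 1,1-disubstituted C5=C19 alkene gives the tertiary radical 13, which closes ring A by 6-exo-trig Giese addition to C10 of the enal; the α-formyl radical 14 is then reduced by Fe(II) to an iron(III) enolate, which closes ring B by a 6-(enolexo)-exo-trig aldol addition of C9 to the C8 methyl ketone. The closest known reaction type is the iron-hydride-initiated radical–polar crossover (Giese/aldol) annulation and polycyclization of alkene-tethered enals and ketones, which likewise builds a formyl-bearing quaternary carbon next to a tertiary carbinol. C10 is set by the C1 silyloxy centre: in the chair transition state C1–H lies in the enal plane (A1,3 strain with C20) and the radical enters anti to the C1–O bond, so that OTBS and the C10–C9 bond become trans-diequatorial; C5 follows from the same chair, with the large dioxolanyl branch pseudo-equatorial and C19 axial, which gives the trans ring fusion. C8 is set in the chair aldol transition state, with the ketone methyl C17 equatorial and C9 entering anti to the C7–O bond (Felkin–Anh), which puts O8 axial (β). C9 is set by the closed, iron-bridged aldol transition state, which holds the formyl group gauche to the new O8 and therefore equatorial (β), with C20 axial (α). The step needs HAT to select the 1,1-disubstituted alkene over the trisubstituted enal alkene (the usual donor/acceptor order of HAT Giese couplings) and aldol capture to outrun enolate protonation, which the six-membered closure onto an α-alkoxy ketone and a medium low in alcohol should secure; the (S,S)-acetonide is the matched diol, with both C–O bonds equatorial on the new ring B.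

**Step 9**
Reactants: 15 trans-decalin hydroxy aldehyde
Product: 16 trans-decalin keto aldehyde (C4 ketone; otherwise as 15)
Conditions: Dess–Martin periodinane, CH2Cl2, 0 °C
Reagents that add atoms: none
Why: Dess–Martin oxidation of the only secondary alcohol; the tertiary C8 hydroxyl and the non-enolisable C11 aldehyde are inert.

**Step 10**
Reactants: 16 trans-decalin keto aldehyde
Product: 17 (11S)-homoallylic alcohol (C11–OH; C12H2–C13(=CH2)–C16H2Br on C9)
Conditions: In powder (2 equiv), 3-bromo-2-(bromomethyl)prop-1-ene (5 equiv), THF/H2O (4:1), rt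
Reagents that add atoms: 3-bromo-2-(bromomethyl)prop-1-ene (C=C(CBr)CBr)
Why: Barbier allylation with the allylindium reagent is selective for the aldehyde over the hindered C4 ketone; C11 (S) is set by chelation of indium between O8 and the aldehyde oxygen, with C–C bond formation on the carbonyl face remote from the C1 silyloxy group, which lies syn-pentane to C11.

**Step 11**
Reactants: 17 (11S)-homoallylic alcohol
Product: 18 C16 acrylate (C11–OH free)
Conditions: potassium acrylate (1.5 equiv), Bu4NI (10 mol %), DMF, rt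
Reagents that add atoms: potassium acrylate (C=CC(=O)[O-].[K+])
Why: SN2 displacement of the allylic bromide by the carboxylate, which is far more nucleophilic than the neutral hindered C11 hydroxyl.

**Step 12**
Reactants: 18 C16 acrylate
Product: 19 C16 acrylate 11-O-isobutyrate
Conditions: (i-PrCO)2O, DMAP, Et3N, CH2Cl2, rt → 40 °C
Reagents that add atoms: isobutyric anhydride (CC(C)C(=O)OC(=O)C(C)C)
Why: DMAP-catalysed acylation of the only secondary alcohol; the tertiary C8 hydroxyl next to the quaternary C9 should not be acylated.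

**Step 13**
Reactants: 19 C16 acrylate 11-O-isobutyrate
Product: 20 butenolide ketone (15,16-olide with C13=C14; C4 ketone)
Conditions: second-generation Ru benzylidene metathesis catalyst (Grubbs II, 10 mol %), toluene, 80 °C, 0.005 M
Reagents that add atoms: none
Why: Ring-closing metathesis of the acrylate with the 1,1-disubstituted C13 alkene gives the β-substituted butenolide with loss of ethylene.

**Step 14**
Reactants: 20 butenolide ketone
Product: 21 4(18)-ene (exocyclic methylene; 6,7-acetonide; 1-OTBS)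
Conditions: pre-formed CH2Br2/Zn/TiCl4 reagent, CH2Cl2/THF, 0 °C → rt
Reagents that add atoms: dibromomethane (BrCBr)
Why: Lombardo methylenation is non-basic and selective for ketones over esters and lactones, so the hindered C4 ketone should give the exocyclic alkene without enolisation or attack on the butenolide.

**Step 15**
Reactants: 21 4(18)-ene acetonide
Product: 22 6α,7β,8β-triol (1-OTBS; 11-O-isobutyrate)
Conditions: AcOH/THF/H2O (3:1:1), 40 °C
Reagents that add atoms: none
Why: Acid hydrolysis of the strained trans-fused acetonide; the hindered secondary TBS ether, the esters and the exocyclic alkene should tolerate dilute acetic acid.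

**Step 16**
Reactants: 22 6α,7β,8β-triol
Product: 25 6-O-acetate 7β,8β-diol, via 7,8-O-phenylboronate 23 (not isolated), via 6-O-acetyl boronate 24 (not isolated)
Conditions: PhB(OH)2 (1.1 equiv), toluene, 4 Å MS, rt; then Ac2O, pyridine, DMAP (cat.), 0 °C → rt; then H2O2, pH 7 phosphate buffer, THF, 0 °C
Reagents that add atoms: acetic anhydride (CC(=O)OC(C)=O); phenylboronic acid (OB(O)c1ccccc1)
Why: The cis-7,8-diol is masked as its cyclic phenylboronate (the trans-diequatorial 6,7-diol forms the more strained five-membered boronate far less readily), the remaining C6 hydroxyl is acetylated (DMAP-catalysed acylation), and the boronate is removed by oxidative B–C cleavage and hydrolysis, so that the boron and phenyl atoms are carried only by 23 and 24.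

**Step 17**
Reactants: 25 6-O-acetate 7β,8β-diol
Product: 26 1-O-TBS ether of the target (6-OAc; 7-O- and 11-O-isobutyrate; 8-OH)
Conditions: (i-PrCO)2O, DMAP, Et3N, CH2Cl2, 0 °C → rt
Reagents that add atoms: isobutyric anhydride (CC(C)C(=O)OC(=O)C(C)C)
Why: DMAP-catalysed acylation of the C7 secondary alcohol; the tertiary C8 hydroxyl stays free.

**Step 18**
Reactants: 26 1-O-TBS ether of the target
Product: 27 CNP0325163.1 (target)
Conditions: HF·pyridine, pyridine/THF, 0 °C → rt
Reagents that add atoms: none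
Why: Fluoride-mediated desilylation frees the 1β-hydroxyl; the esters, the butenolide and the exocyclic alkene should be stable to buffered HF·pyridine.

**Compound list**

1 | dimethyl (4S,5S)-2,2-dimethyl-1,3-dioxolane-4,5-dicarboxylate | COC(=O)[C@H]1OC(C)(C)O[C@@H]1C(=O)OC | starting material
2 | (4S,5S)-N4,N5-dimethoxy-N4,N5,2,2-tetramethyl-1,3-dioxolane-4,5-dicarboxamide (bis-Weinreb amide) | CON(C)C(=O)[C@H]1OC(C)(C)O[C@@H]1C(=O)N(C)OC | intermediate
3 | (4S,5S)-4,5-diacetyl-2,2-dimethyl-1,3-dioxolane | CC(=O)[C@H]1OC(C)(C)O[C@@H]1C(C)=O | intermediate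
4 | 1-[(4S,5S)-5-acetyl-2,2-dimethyl-1,3-dioxolan-4-yl]ethenyl trifluoromethanesulfonate | CC(=O)[C@H]1OC(C)(C)O[C@@H]1C(=C)OS(=O)(=O)C(F)(F)F | intermediate
5 | (5R)-5-(hydroxymethyl)oxolan-2-one | O=C1CC[C@@H](O1)CO | starting material
6 | (2R)-5-oxooxolane-2-carbaldehyde (lactone aldehyde) | O=C1CC[C@@H](O1)C=O | intermediate
7 | ethyl (2E)-2-methyl-3-[(2R)-5-oxooxolan-2-yl]prop-2-enoate | O=C1CC[C@@H](O1)/C=C(\C)C(=O)OCC | intermediate
8 | ethyl (2E,4R)-4-hydroxy-7-[methoxy(methyl)amino]-2-methyl-7-oxohept-2-enoate (hydroxy Weinreb amide) | CON(C)C(=O)CC[C@@H](O)/C=C(\C)C(=O)OCC | intermediate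
9 | ethyl (2E,4R)-4-(tert-butyldimethylsilyloxy)-7-[methoxy(methyl)amino]-2-methyl-7-oxohept-2-enoate | CON(C)C(=O)CC[C@@H](O[Si](C)(C)C(C)(C)C)/C=C(\C)C(=O)OCC | intermediate
10 | (4R,5E)-4-(tert-butyldimethylsilyloxy)-7-hydroxy-6-methylhept-5-enal | O=CCC[C@@H](O[Si](C)(C)C(C)(C)C)/C=C(\C)CO | intermediate
11 | 1-[(4S,5R)-5-[(3R,6R,7E)-6-(tert-butyldimethylsilyloxy)-3,9-dihydroxy-8-methylnona-1,7-dien-2-yl]-2,2-dimethyl-1,3-dioxolan-4-yl]ethanone (seco-diol) | CC(=O)[C@H]1OC(C)(C)O[C@@H]1C(=C)[C@H](O)CC[C@@H](O[Si](C)(C)C(C)(C)C)/C=C(\C)CO | intermediate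
12 | (2E,4R,7R)-8-[(4R,5S)-5-acetyl-2,2-dimethyl-1,3-dioxolan-4-yl]-4-(tert-butyldimethylsilyloxy)-7-hydroxy-2-methylnona-2,8-dienal | CC(=O)[C@H]1OC(C)(C)O[C@@H]1C(=C)[C@H](O)CC[C@@H](O[Si](C)(C)C(C)(C)C)/C=C(\C)C=O | intermediate
13 | C5 tertiary radical of 12 (H added at C19) | CC(=O)[C@H]1OC(C)(C)O[C@@H]1[C](C)[C@H](O)CC[C@@H](O[Si](C)(C)C(C)(C)C)/C=C(\C)C=O | intermediate
14 | monocyclic C9 α-formyl radical (ring A closed; reduced in the flask to the iron enolate) | O[C@@H]1CC[C@@H](O[Si](C)(C)C(C)(C)C)[C@H]([C](C)C=O)[C@@]1(C)[C@H]2OC(C)(C)O[C@@H]2C(C)=O | intermediate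
15 | trans-decalin hydroxy aldehyde (1β-OTBS; 4α-OH; 5α-CH3; 6α,7β-O-isopropylidene; 8β-OH; 8α-CH3; 9α-CH3; 9β-CHO; 10β-H) | O[C@@H]1CC[C@@H](O[Si](C)(C)C(C)(C)C)[C@H]2[C@@]1(C)[C@@H](OC(C)(C)O3)[C@H]3[C@](C)(O)[C@]2(C)C=O | intermediate
16 | trans-decalin keto aldehyde (C4 ketone; otherwise as 15) | O=C1CC[C@@H](O[Si](C)(C)C(C)(C)C)[C@H]2[C@@]1(C)[C@@H](OC(C)(C)O3)[C@H]3[C@](C)(O)[C@]2(C)C=O | intermediate
17 | (11S)-homoallylic alcohol with the 2-(bromomethyl)allyl group on C11 | O=C1CC[C@@H](O[Si](C)(C)C(C)(C)C)[C@H]2[C@@]1(C)[C@@H](OC(C)(C)O3)[C@H]3[C@](C)(O)[C@]2(C)[C@H](CC(=C)CBr)O | intermediate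
18 | C16 acrylate with free C11 hydroxyl | O=C1CC[C@@H](O[Si](C)(C)C(C)(C)C)[C@H]2[C@@]1(C)[C@@H](OC(C)(C)O3)[C@H]3[C@](C)(O)[C@]2(C)[C@H](CC(=C)COC(=O)C=C)O | intermediate
19 | C16 acrylate 11-O-isobutyrate | O=C1CC[C@@H](O[Si](C)(C)C(C)(C)C)[C@H]2[C@@]1(C)[C@@H](OC(C)(C)O3)[C@H]3[C@](C)(O)[C@]2(C)[C@H](CC(=C)COC(=O)C=C)OC(=O)C(C)C | intermediate
20 | butenolide ketone (15,16-olide; C4 ketone; 6,7-acetonide; 1-OTBS) | O=C1CC[C@@H](O[Si](C)(C)C(C)(C)C)[C@H]2[C@@]1(C)[C@@H](OC(C)(C)O3)[C@H]3[C@](C)(O)[C@]2(C)[C@H](CC1=CC(=O)OC1)OC(=O)C(C)C | intermediate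
21 | 4(18)-ene (exocyclic methylene; 6,7-acetonide; 1-OTBS) | C=C1CC[C@@H](O[Si](C)(C)C(C)(C)C)[C@H]2[C@@]1(C)[C@@H](OC(C)(C)O3)[C@H]3[C@](C)(O)[C@]2(C)[C@H](CC1=CC(=O)OC1)OC(=O)C(C)C | intermediate
22 | 6α,7β,8β-triol (1-OTBS; 11-O-isobutyrate) | C=C1CC[C@@H](O[Si](C)(C)C(C)(C)C)[C@H]2[C@@]1(C)[C@@H](O)[C@H](O)[C@](C)(O)[C@]2(C)[C@H](CC1=CC(=O)OC1)OC(=O)C(C)C | intermediate
23 | 7,8-O-phenylboronate of 22 | C=C1CC[C@@H](O[Si](C)(C)C(C)(C)C)[C@H]2[C@@]1(C)[C@@H](O)[C@H](OB(c4ccccc4)O3)[C@@]3(C)[C@]2(C)[C@H](CC1=CC(=O)OC1)OC(=O)C(C)C | intermediate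
24 | 6-O-acetyl 7,8-O-phenylboronate | C=C1CC[C@@H](O[Si](C)(C)C(C)(C)C)[C@H]2[C@@]1(C)[C@@H](OC(C)=O)[C@H](OB(c4ccccc4)O3)[C@@]3(C)[C@]2(C)[C@H](CC1=CC(=O)OC1)OC(=O)C(C)C | intermediate
25 | 6-O-acetate 7β,8β-diol (1-OTBS; 11-O-isobutyrate) | C=C1CC[C@@H](O[Si](C)(C)C(C)(C)C)[C@H]2[C@@]1(C)[C@@H](OC(C)=O)[C@H](O)[C@](C)(O)[C@]2(C)[C@H](CC1=CC(=O)OC1)OC(=O)C(C)C | intermediate
26 | 1-O-TBS ether of the target | C=C1CC[C@@H](O[Si](C)(C)C(C)(C)C)[C@H]2[C@@]1(C)[C@@H](OC(C)=O)[C@H](OC(=O)C(C)C)[C@](C)(O)[C@]2(C)[C@H](CC1=CC(=O)OC1)OC(=O)C(C)C | intermediate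
27 | CNP0325163.1 | C=C1CC[C@@H](O)[C@H]2[C@@]1(C)[C@@H](OC(C)=O)[C@H](OC(=O)C(C)C)[C@](C)(O)[C@]2(C)[C@H](CC1=CC(=O)OC1)OC(=O)C(C)C | target

**Step count**

Total steps: 18. Longest linear sequence: 16 steps (5 → 27, steps 3–18); the tartrate branch (1 → 4) adds 2 steps.

**Steps most likely to fail**

Step 8 (key step). The iron enolate may be protonated before ring B closes. The C5 radical may also take the activated C1–H by 1,5-hydrogen transfer instead of cyclising, or the aldol may show poor facial control at C8/C9. The C6 centre next to the radical may also oppose the chair preference at C5. The fallback sets out from 12 and comes back at 15. The HAT Giese cyclization alone is run under protic, enolate-quenching conditions (Fe(acac)3, PhSiH3, EtOH/ethylene glycol) to give the monocyclic keto-aldehyde F1 (ring A closed, C9–H). Ring B is then closed in a separate, reversible base-mediated intramolecular aldol addition (catalytic KOt-Bu in t-BuOH/THF at 0 °C), which should return 15. This separates control at C5/C10 from control at C8/C9 and lets the aldol equilibrate.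

Step 10. Facial selectivity at C11 may be poor if the addition does not pass through the O8/O11 chelate. The fallback sets out from 15 and comes back at 19. It sets C11 by reagent-controlled hydride delivery instead of C–C bond formation, and it keeps C4 as a protected carbinol until C11 is secured, so that the C11 ketone is the only ketone present in the reduction. Silylation of the C4 hydroxyl of 15 (TESCl, imidazole, DMF, 0 °C; the tertiary C8 hydroxyl does not react) gives the 4-O-triethylsilyl aldehyde F2. Indium Barbier allylation under the conditions of step 10 gives the homoallylic alcohol F3, at this point as a C11 epimer mixture. Dess–Martin oxidation gives the C11 ketone F4, which is kept free of base. CBS reduction ((R)-methyl oxazaborolidine, catecholborane, toluene, −78 °C; C9 as the large group) should then return F3 as the single 11S alcohol. Acrylate displacement as in step 11 gives the acrylate F5, and isobutyrylation as in step 12 gives the 11-O-isobutyrate F6. Selective removal of the triethylsilyl group in the presence of the hindered C1 TBS ether (HF·pyridine, pyridine/THF, 0 °C) gives the C4 carbinol F7, and Dess–Martin oxidation returns 19.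

Step 14. Methylenation of the neopentyl C4 ketone may be too slow, so that the Lewis-acidic reagent erodes the acetonide or the silyl ether first. The fallback sets out from 16 and comes back at 21, and moves the methylenation to an intermediate without ester groups, where a forcing Wittig reaction can be used. Barbier allylation of 16 with tert-butyl{[2-(bromomethyl)prop-2-en-1-yl]oxy}dimethylsilane and indium gives the silyl ether alcohol F8. Wittig methylenation (Ph3P=CH2 from Ph3PCH3Br/KOt-Bu, toluene, 80 °C) gives the 4(18)-ene F9. Selective removal of the primary allylic TBS group (HF·pyridine/pyridine, 0 °C) gives the diol F10. Acryloylation of the primary hydroxyl (acryloyl chloride, i-Pr2NEt, −78 °C) gives the acrylate F11. Isobutyrylation at C11 gives the acrylate isobutyrate F12. Ring-closing metathesis as in step 13 returns 21; the hindered C4 methylene should not take part.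

**Further compounds**

F1 | step 8 | monocyclic keto-aldehyde (ring A closed; C9–H, epimerisable; 1β-OTBS; 4α-OH) | O[C@@H]1CC[C@@H](O[Si](C)(C)C(C)(C)C)[C@H](C(C)C=O)[C@@]1(C)[C@H]2OC(C)(C)O[C@@H]2C(C)=O
F2 | step 10 | 4-O-triethylsilyl ether of hydroxy aldehyde 15 | CC[Si](CC)(CC)O[C@@H]1CC[C@@H](O[Si](C)(C)C(C)(C)C)[C@H]2[C@@]1(C)[C@@H](OC(C)(C)O3)[C@H]3[C@](C)(O)[C@]2(C)C=O
F3 | step 10 | (11S)-homoallylic alcohol with the 2-(bromomethyl)allyl group on C11 (4-O-TES) | CC[Si](CC)(CC)O[C@@H]1CC[C@@H](O[Si](C)(C)C(C)(C)C)[C@H]2[C@@]1(C)[C@@H](OC(C)(C)O3)[C@H]3[C@](C)(O)[C@]2(C)[C@H](CC(=C)CBr)O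
F4 | step 10 | C11 ketone of F3 (4-O-TES) | CC[Si](CC)(CC)O[C@@H]1CC[C@@H](O[Si](C)(C)C(C)(C)C)[C@H]2[C@@]1(C)[C@@H](OC(C)(C)O3)[C@H]3[C@](C)(O)[C@]2(C)C(=O)CC(=C)CBr
F5 | step 10 | C16 acrylate with free C11 hydroxyl (4-O-TES) | CC[Si](CC)(CC)O[C@@H]1CC[C@@H](O[Si](C)(C)C(C)(C)C)[C@H]2[C@@]1(C)[C@@H](OC(C)(C)O3)[C@H]3[C@](C)(O)[C@]2(C)[C@H](CC(=C)COC(=O)C=C)O
F6 | step 10 | C16 acrylate 11-O-isobutyrate (4-O-TES) | CC[Si](CC)(CC)O[C@@H]1CC[C@@H](O[Si](C)(C)C(C)(C)C)[C@H]2[C@@]1(C)[C@@H](OC(C)(C)O3)[C@H]3[C@](C)(O)[C@]2(C)[C@H](CC(=C)COC(=O)C=C)OC(=O)C(C)C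
F7 | step 10 | C16 acrylate 11-O-isobutyrate with free 4α-hydroxyl | O[C@@H]1CC[C@@H](O[Si](C)(C)C(C)(C)C)[C@H]2[C@@]1(C)[C@@H](OC(C)(C)O3)[C@H]3[C@](C)(O)[C@]2(C)[C@H](CC(=C)COC(=O)C=C)OC(=O)C(C)C
F8 | step 14 | (11S)-homoallylic alcohol with C16–OTBS (C4 ketone) | O=C1CC[C@@H](O[Si](C)(C)C(C)(C)C)[C@H]2[C@@]1(C)[C@@H](OC(C)(C)O3)[C@H]3[C@](C)(O)[C@]2(C)[C@H](CC(=C)CO[Si](C)(C)C(C)(C)C)O
F9 | step 14 | 4(18)-ene of F8 | C=C1CC[C@@H](O[Si](C)(C)C(C)(C)C)[C@H]2[C@@]1(C)[C@@H](OC(C)(C)O3)[C@H]3[C@](C)(O)[C@]2(C)[C@H](CC(=C)CO[Si](C)(C)C(C)(C)C)O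
F10 | step 14 | 11,16-diol (4(18)-ene; 1-OTBS) | C=C1CC[C@@H](O[Si](C)(C)C(C)(C)C)[C@H]2[C@@]1(C)[C@@H](OC(C)(C)O3)[C@H]3[C@](C)(O)[C@]2(C)[C@H](CC(=C)CO)O
F11 | step 14 | C16 acrylate with free C11 hydroxyl (4(18)-ene) | C=C1CC[C@@H](O[Si](C)(C)C(C)(C)C)[C@H]2[C@@]1(C)[C@@H](OC(C)(C)O3)[C@H]3[C@](C)(O)[C@]2(C)[C@H](CC(=C)COC(=O)C=C)O
F12 | step 14 | C16 acrylate 11-O-isobutyrate (4(18)-ene) | C=C1CC[C@@H](O[Si](C)(C)C(C)(C)C)[C@H]2[C@@]1(C)[C@@H](OC(C)(C)O3)[C@H]3[C@](C)(O)[C@]2(C)[C@H](CC(=C)COC(=O)C=C)OC(=O)C(C)C
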